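**Retrosynthetic overview**
- The last disconnection is the C6 ester (angeloylation of an α‑ketol); the ring ketone comes from oxidation of a C1 carbinol, and both angelates are delivered by one preformed angelic 2,4,6‑trichlorobenzoic mixed anhydride.
- Both oxiranes are made late: the ring oxirane first, by hydroxyl‑directed epoxidation of the C1 allylic alcohol (from Luche reduction of the enone), the side‑chain oxirane second, by Shi epoxidation of a prenyl alkene. The carbocycle is never built; it is the ring of (R)‑(−)‑carvone.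
- The prenyl alkene comes from an allyl group by cross‑metathesis with 2‑methylbut‑2‑ene.
- Key C–C bond C8–C9: intermolecular Brown asymmetric allylation of a carvone‑derived α‑substituted acrolein (C10 fragment) with an allylborane (C3 fragment), which sets C8.
- The enal comes from (R)‑carvone by α′‑hydroxylation (Rubottom, sets C6), silylation, ene‑chlorination of the isopropenyl methyl, acetate displacement, methanolysis and oxidation.

Assumption: bought reagents and catalysts are not numbered; locants are those of carvone for the ring (C1 carbonyl, C2 methyl‑bearing, C5 side‑chain‑bearing, C6 oxygenated) and C7 (=CH2 carbon), C8 (carbinol), C9, C10, C11 (CMe2) along the side chain; TBS = tert‑butyldimethylsilyl, Ipc = isopinocampheyl.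

**Step 1**
Reactants: 1 (R)‑(−)‑carvone
Product: 3 trimethylsilyl dienol ether of carvone (C1–O–SiMe3; C1=C6 and C2=C3 double bonds), via lithium dienolate 2 (not isolated)
Conditions: LiN(iPr)2 (1.1 equiv), THF, −78 °C; Me3SiCl (1.3 equiv), −78 → 0 °C; pentane, filter, concentrate
Reagents that add atoms: chlorotrimethylsilane, C[Si](C)(C)Cl; lithium diisopropylamide, [Li+].CC(C)[N-]C(C)C (lithium held by 2 only)
Why: Kinetic deprotonation of the enone at the α′‑CH2 (C6) by the hindered amide and O‑silylation give the cross‑conjugated silyl dienol ether (silyl enol ether formation) without touching C5.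

**Step 2**
Reactants: 3 trimethylsilyl dienol ether of carvone
Product: 5 (5S,6S)‑6‑hydroxycarvone (OH trans to isopropenyl), via silyloxy ketone 4 (not isolated)
Conditions: mCPBA (1.05 equiv), CH2Cl2/hexane, −20 → 0 °C; then 1 M HCl, THF, 0 °C
Reagents that add atoms: 3‑chloroperoxybenzoic acid, OOC(=O)c1cccc(Cl)c1
Why: Rubottom oxidation, in which the peracid attacks only the electron‑rich enol ether double bond from the face anti to the C5 isopropenyl group, so that silyloxy‑oxirane rearrangement and hydrolysis give the 5,6‑trans α′‑hydroxy ketone (C6 S).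

**Step 3**
Reactants: 5 (5S,6S)‑6‑hydroxycarvone
Product: 6 (5S,6S)‑6‑(TBS‑oxy)carvone
Conditions: TBSCl (1.3 equiv), imidazole (2.5 equiv), DMF, rt
Reagents that add atoms: tert‑butyldimethylsilyl chloride, CC(C)(C)[Si](C)(C)Cl
Why: Imidazole‑promoted silylation of the secondary α‑ketol gives a robust silyl ether that masks the C6 oxygen until step 16.

**Step 4**
Reactants: 6 (5S,6S)‑6‑(TBS‑oxy)carvone
Product: 7 allylic chloride (isopropenyl CH3 converted into C(=CH2)CH2Cl)
Conditions: Ca(OCl)2 (0.7 equiv), CO2 (dry ice), CH2Cl2/H2O, 0 °C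
Reagents that add atoms: calcium hypochlorite, [Ca+2].[O-]Cl.[O-]Cl (chlorine, delivered as HOCl)
Why: Ene‑type allylic chlorination by HOCl generated in the flask attacks only the electron‑rich 1,1‑disubstituted alkene, and proton loss from the methyl group gives the 2‑(chloromethyl)allyl unit while the enone is inert.

**Step 5**
Reactants: 7 allylic chloride
Product: 8 allylic acetate
Conditions: KOAc (3 equiv), Bu4NI (0.1 equiv), DMF, 50 °C
Reagents that add atoms: potassium acetate, [K+].CC([O-])=O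
Why: Iodide‑assisted SN2 displacement of the primary allylic chloride by acetate (SN2′ attack would give the same product).

**Step 6**
Reactants: 8 allylic acetate
Product: 9 primary allylic alcohol
Conditions: K2CO3 (0.2 equiv), MeOH, 0 °C
Reagents that add atoms: none
Why: Base‑catalysed transesterification (methanolysis) removes the unhindered primary acetate under conditions that leave the silyl ether and enone intact.

**Step 7**
Reactants: 9 primary allylic alcohol
Product: 10 α‑substituted acrolein (C8 aldehyde)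
Conditions: Dess–Martin periodinane (1.2 equiv), pyridine, CH2Cl2, 0 °C → rt; used crude at once
Reagents that add atoms: none
Why: Dess–Martin oxidation converts the primary allylic alcohol to the enal under buffered conditions without affecting the silyl ether.

**Step 8**
Reactants: 10 α‑substituted acrolein
Product: 12 (3S)‑homoallylic alcohol (C8–OH; allyl on C8), via borinate ester 11 (not isolated)
Conditions: (−)‑Ipc2BOMe (1.3 equiv), CH2=CHCH2MgBr (1.2 equiv), Et2O, 0 °C → rt; then 10, −78 °C, 2 h; HOCH2CH2NH2, −78 °C → rt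
Reagents that add atoms: allylmagnesium bromide, C=CC[Mg]Br (allyl group); (−)‑B‑methoxydiisopinocampheylborane, COB([C@@H]1C[C@@H]2C[C@H]([C@H]1C)C2(C)C)[C@@H]1C[C@@H]2C[C@H]([C@H]1C)C2(C)C (Ipc2B held by 11 only)
Why: Brown asymmetric allylboration (carbonyl allylation) joins the two fragments at C8–C9, the allylborane adding to the aldehyde much faster than to the hindered ring ketone through a closed chair transition state in which the (+)‑α‑pinene‑derived Ipc groups direct attack to the Si face (same sense as benzaldehyde → (S)‑alcohol), which sets C8 as S.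

**Step 9**
Reactants: 12 (3S)‑homoallylic alcohol
Product: 13 (3S)‑prenyl carbinol (CH2CH=CMe2 on C8)
Conditions: 2‑methylbut‑2‑ene (large excess), second‑generation Hoveyda–Grubbs catalyst [RuCl2(H2IMes)(=CH‑C6H4‑2‑OiPr)] (5 mol%), CH2Cl2, rt
Reagents that add atoms: 2‑methylbut‑2‑ene, CC=C(C)C
Why: Olefin cross‑metathesis engages only the monosubstituted alkene and caps it as the trisubstituted prenyl alkene with loss of propene, the 1,1‑disubstituted and enone alkenes being inert.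

**Step 10**
Reactants: 14 angelic acid
Product: 15 angelic 2,4,6‑trichlorobenzoic mixed anhydride (one batch, sized for steps 11 and 17)
Conditions: 2,4,6‑trichlorobenzoyl chloride (1.0 equiv), Et3N (1.05 equiv), toluene, rt, 2 h; filter off Et3N·HCl under argon; filtrate titrated and kept as a dry toluene stock solution at −20 °C
Reagents that add atoms: 2,4,6‑trichlorobenzoyl chloride, O=C(Cl)c1c(Cl)cc(Cl)cc1Cl
Why: Yamaguchi activation, in which the triethylammonium carboxylate of 14 attacks the aroyl chloride to give the mixed anhydride without a nucleophilic amine catalyst, so the Z alkene is kept, and the two ortho chlorines shield the aroyl carbonyl so that the anhydride stores cold and later transfers only the angeloyl group.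

**Step 11**
Reactants: 13 (3S)‑prenyl carbinol; 15 angelic 2,4,6‑trichlorobenzoic mixed anhydride
Product: 16 C8 angelate enone
Conditions: 15 (3 equiv, toluene stock solution), Et3N (3 equiv), toluene, 75 °C
Reagents that add atoms: none
Why: Yamaguchi esterification with the preformed mixed anhydride acylates the carbinol oxygen at the unhindered angeloyl carbonyl with retention at C8, and the absence of a nucleophilic amine catalyst avoids Z → E isomerisation of the angelate.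

**Step 12**
Reactants: 16 C8 angelate enone
Product: 17 C1 allylic alcohol (OH cis to the side chain, trans to OTBS)
Conditions: NaBH4 (1 equiv), CeCl3·7H2O (1.1 equiv), MeOH, −78 °C
Reagents that add atoms: none
Why: Luche reduction is 1,2‑selective and delivers hydride axially to the half‑chair with the C5 and C6 substituents pseudo‑equatorial (as in carvone → cis‑carveol), giving the equatorial C1 alcohol (C1 S) and leaving the esters untouched.

**Step 13**
Reactants: 17 C1 allylic alcohol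
Product: 18 ring epoxy alcohol (2,3‑oxirane cis to C1–OH and to the side chain)
Conditions: VO(acac)2 (5 mol%), t‑BuOOH (1.5 equiv, decane), CH2Cl2, 0 °C → rt
Reagents that add atoms: tert‑butyl hydroperoxide, CC(C)(C)OO
Why: Vanadium‑catalysed hydroxyl‑directed epoxidation delivers oxygen from the metal‑bound C1 alkoxide to the same face of the C2=C3 bond, setting C2 and C3 cis to the hydroxyl while the non‑allylic alkenes do not react.

**Step 14**
Reactants: 18 ring epoxy alcohol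
Product: 19 bis‑epoxy alcohol ((10R)‑10,11‑oxirane)
Conditions: 1,2:4,5‑di‑O‑isopropylidene‑β‑D‑erythro‑2,3‑hexodiulo‑2,6‑pyranose (Shi ketone, 0.3 equiv), Oxone (2KHSO5·KHSO4·K2SO4), K2CO3, Bu4NHSO4, aq Na2B4O7/Na2EDTA buffer, MeCN/CH2(OMe)2, 0 °C
Reagents that add atoms: potassium peroxymonosulfate, [K+].OOS([O-])(=O)=O
Why: Shi asymmetric epoxidation, in which the chiral dioxirane from the D‑fructose‑derived ketone epoxidises only the electron‑rich trisubstituted alkene through the spiro transition state and sets C10 as R under catalyst control.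

**Step 15**
Reactants: 19 bis‑epoxy alcohol
Product: 20 bis‑epoxy ketone (C6–OTBS)
Conditions: Dess–Martin periodinane (1.5 equiv), pyridine, CH2Cl2, 0 °C → rt
Reagents that add atoms: none
Why: Dess–Martin oxidation of the secondary C1 alcohol under buffered non‑acidic conditions preserves both oxiranes, the silyl ether and the ester.

**Step 16**
Reactants: 20 bis‑epoxy ketone
Product: 21 bis‑epoxy α′‑hydroxy ketone (C6–OH)
Conditions: Bu4NF/AcOH (1:1, 3 equiv), THF, 0 °C → rt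
Reagents that add atoms: none
Why: Fluoride‑mediated desilylation buffered with acetic acid cleaves the α‑keto silyl ether near neutrality, so neither oxirane opens and C6 is not epimerised.

**Step 17**
Reactants: 21 bis‑epoxy α′‑hydroxy ketone; 15 angelic 2,4,6‑trichlorobenzoic mixed anhydride
Product: 22 target (CNP0247177.2)
Conditions: 15 (4 equiv, toluene stock solution), Et3N (4 equiv), toluene, 70 °C
Reagents that add atoms: none
Why: Yamaguchi esterification of the α‑ketol oxygen with the preformed mixed anhydride proceeds with retention at C6, the amine base scavenges the liberated aroic acid so the oxiranes survive, and the absence of a nucleophilic catalyst keeps the Z geometry of both angelates.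

**Compound list**
1 | (R)‑(−)‑carvone, (5R)‑2‑methyl‑5‑(prop‑1‑en‑2‑yl)cyclohex‑2‑en‑1‑one | C=C(C)[C@@H]1CC=C(C)C(=O)C1 | starting material
2 | lithium (3R)‑6‑methyl‑3‑(prop‑1‑en‑2‑yl)cyclohexa‑1,5‑dien‑1‑olate | C=C(C)[C@@H]1CC=C(C)C([O-])=C1.[Li+] | intermediate (not isolated)
3 | trimethyl{[(3R)‑6‑methyl‑3‑(prop‑1‑en‑2‑yl)cyclohexa‑1,5‑dien‑1‑yl]oxy}silane | C=C(C)[C@@H]1CC=C(C)C(O[Si](C)(C)C)=C1 | intermediate
4 | (5S,6S)‑2‑methyl‑5‑(prop‑1‑en‑2‑yl)‑6‑[(trimethylsilyl)oxy]cyclohex‑2‑en‑1‑one | C=C(C)[C@@H]1CC=C(C)C(=O)[C@H]1O[Si](C)(C)C | intermediate (not isolated)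
5 | (5S,6S)‑6‑hydroxy‑2‑methyl‑5‑(prop‑1‑en‑2‑yl)cyclohex‑2‑en‑1‑one | C=C(C)[C@@H]1CC=C(C)C(=O)[C@H]1O | intermediate
6 | (5S,6S)‑6‑[(tert‑butyldimethylsilyl)oxy]‑2‑methyl‑5‑(prop‑1‑en‑2‑yl)cyclohex‑2‑en‑1‑one | C=C(C)[C@@H]1CC=C(C)C(=O)[C@H]1O[Si](C)(C)C(C)(C)C | intermediate
7 | (5S,6S)‑6‑[(tert‑butyldimethylsilyl)oxy]‑5‑(3‑chloroprop‑1‑en‑2‑yl)‑2‑methylcyclohex‑2‑en‑1‑one | C=C(CCl)[C@@H]1CC=C(C)C(=O)[C@H]1O[Si](C)(C)C(C)(C)C | intermediate
8 | 2‑[(1S,2S)‑2‑[(tert‑butyldimethylsilyl)oxy]‑4‑methyl‑3‑oxocyclohex‑4‑en‑1‑yl]prop‑2‑en‑1‑yl acetate | C=C(COC(C)=O)[C@@H]1CC=C(C)C(=O)[C@H]1O[Si](C)(C)C(C)(C)C | intermediate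
9 | (5S,6S)‑6‑[(tert‑butyldimethylsilyl)oxy]‑5‑(3‑hydroxyprop‑1‑en‑2‑yl)‑2‑methylcyclohex‑2‑en‑1‑one | C=C(CO)[C@@H]1CC=C(C)C(=O)[C@H]1O[Si](C)(C)C(C)(C)C | intermediate
10 | 2‑[(1S,2S)‑2‑[(tert‑butyldimethylsilyl)oxy]‑4‑methyl‑3‑oxocyclohex‑4‑en‑1‑yl]prop‑2‑enal | C=C(C=O)[C@@H]1CC=C(C)C(=O)[C@H]1O[Si](C)(C)C(C)(C)C | intermediate
11 | (3S)‑2‑[(1S,2S)‑2‑[(tert‑butyldimethylsilyl)oxy]‑4‑methyl‑3‑oxocyclohex‑4‑en‑1‑yl]hexa‑1,5‑dien‑3‑yl diisopinocampheylborinate (Ipc from (+)‑α‑pinene) | C=C([C@H](CC=C)OB([C@@H]2C[C@@H]3C[C@H]([C@H]2C)C3(C)C)[C@@H]2C[C@@H]3C[C@H]([C@H]2C)C3(C)C)[C@@H]1CC=C(C)C(=O)[C@H]1O[Si](C)(C)C(C)(C)C | intermediate (not isolated)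
12 | (5S,6S)‑6‑[(tert‑butyldimethylsilyl)oxy]‑5‑[(3S)‑3‑hydroxyhexa‑1,5‑dien‑2‑yl]‑2‑methylcyclohex‑2‑en‑1‑one | C=C([C@H](CC=C)O)[C@@H]1CC=C(C)C(=O)[C@H]1O[Si](C)(C)C(C)(C)C | intermediate
13 | (5S,6S)‑6‑[(tert‑butyldimethylsilyl)oxy]‑5‑[(3S)‑3‑hydroxy‑6‑methylhepta‑1,5‑dien‑2‑yl]‑2‑methylcyclohex‑2‑en‑1‑one | C=C([C@H](CC=C(C)C)O)[C@@H]1CC=C(C)C(=O)[C@H]1O[Si](C)(C)C(C)(C)C | intermediate
14 | angelic acid, (2Z)‑2‑methylbut‑2‑enoic acid | C/C=C(/C)C(=O)O | starting material
15 | (2Z)‑2‑methylbut‑2‑enoic 2,4,6‑trichlorobenzoic anhydride | C/C=C(/C)C(=O)OC(=O)c1c(Cl)cc(Cl)cc1Cl | intermediate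
16 | (3S)‑2‑[(1S,2S)‑2‑[(tert‑butyldimethylsilyl)oxy]‑4‑methyl‑3‑oxocyclohex‑4‑en‑1‑yl]‑6‑methylhepta‑1,5‑dien‑3‑yl (2Z)‑2‑methylbut‑2‑enoate | C=C([C@H](CC=C(C)C)OC(=O)/C(C)=C\C)[C@@H]1CC=C(C)C(=O)[C@H]1O[Si](C)(C)C(C)(C)C | intermediate
17 | (3S)‑2‑[(1S,2S,3S)‑2‑[(tert‑butyldimethylsilyl)oxy]‑3‑hydroxy‑4‑methylcyclohex‑4‑en‑1‑yl]‑6‑methylhepta‑1,5‑dien‑3‑yl (2Z)‑2‑methylbut‑2‑enoate (ring OH cis to side chain, trans to OTBS) | C=C([C@H](CC=C(C)C)OC(=O)/C(C)=C\C)[C@@H]1CC=C(C)[C@H](O)[C@H]1O[Si](C)(C)C(C)(C)C | intermediate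
18 | (3S)‑2‑[(1S,3S,4S,5R,6R)‑4‑[(tert‑butyldimethylsilyl)oxy]‑5‑hydroxy‑6‑methyl‑7‑oxabicyclo[4.1.0]heptan‑3‑yl]‑6‑methylhepta‑1,5‑dien‑3‑yl (2Z)‑2‑methylbut‑2‑enoate (oxirane and OH cis to side chain) | C=C([C@H](CC=C(C)C)OC(=O)/C(C)=C\C)[C@@H]1C[C@@H]2O[C@]2(C)[C@H](O)[C@H]1O[Si](C)(C)C(C)(C)C | intermediate
19 | (2S)‑1‑[(2R)‑3,3‑dimethyloxiran‑2‑yl]‑3‑[(1S,3S,4S,5R,6R)‑4‑[(tert‑butyldimethylsilyl)oxy]‑5‑hydroxy‑6‑methyl‑7‑oxabicyclo[4.1.0]heptan‑3‑yl]but‑3‑en‑2‑yl (2Z)‑2‑methylbut‑2‑enoate | C=C([C@H](C[C@H]1OC1(C)C)OC(=O)/C(C)=C\C)[C@@H]1C[C@@H]2O[C@]2(C)[C@H](O)[C@H]1O[Si](C)(C)C(C)(C)C | intermediate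
20 | (2S)‑1‑[(2R)‑3,3‑dimethyloxiran‑2‑yl]‑3‑[(1S,3S,4S,6S)‑4‑[(tert‑butyldimethylsilyl)oxy]‑6‑methyl‑5‑oxo‑7‑oxabicyclo[4.1.0]heptan‑3‑yl]but‑3‑en‑2‑yl (2Z)‑2‑methylbut‑2‑enoate | C=C([C@H](C[C@H]1OC1(C)C)OC(=O)/C(C)=C\C)[C@@H]1C[C@@H]2O[C@]2(C)C(=O)[C@H]1O[Si](C)(C)C(C)(C)C | intermediate
21 | (2S)‑1‑[(2R)‑3,3‑dimethyloxiran‑2‑yl]‑3‑[(1S,3S,4S,6S)‑4‑hydroxy‑6‑methyl‑5‑oxo‑7‑oxabicyclo[4.1.0]heptan‑3‑yl]but‑3‑en‑2‑yl (2Z)‑2‑methylbut‑2‑enoate | C=C([C@H](C[C@H]1OC1(C)C)OC(=O)/C(C)=C\C)[C@@H]1C[C@@H]2O[C@]2(C)C(=O)[C@H]1O | intermediate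
22 | (2S)‑1‑[(2R)‑3,3‑dimethyloxiran‑2‑yl]‑3‑[(1S,3S,4S,6S)‑6‑methyl‑4‑{[(2Z)‑2‑methylbut‑2‑enoyl]oxy}‑5‑oxo‑7‑oxabicyclo[4.1.0]heptan‑3‑yl]but‑3‑en‑2‑yl (2Z)‑2‑methylbut‑2‑enoate | C=C([C@H](C[C@H]1OC1(C)C)OC(=O)/C(C)=C\C)[C@@H]1C[C@@H]2O[C@]2(C)C(=O)[C@H]1OC(=O)/C(C)=C\C | target

**Totals**
Total step count: 17. Longest linear sequence: 16 steps (1 → 22 through steps 1–9 and 11–17); step 10 is a one‑step side branch that makes the mixed anhydride 15 from bought angelic acid 14, and 15 enters at steps 11 and 17.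

**Three steps most likely to fail, with fallbacks**

Step 8. The α‑substituted acrolein 10 is prone to oligomerise, and C8 is set by the reagent alone on a substrate that also carries a ketone. The fallback sets out from 10 and comes back at 12. Indium powder and allyl bromide in THF/H2O (Barbier allylation, aldehyde‑selective) give 12 together with its carbinol epimer, the (3R)‑homoallylic alcohol F1. The two diastereomers are separated on silica. F1 is then inverted by Mitsunobu esterification (4‑nitrobenzoic acid, PPh3, DIAD, THF, 0 °C) to the (3S)‑4‑nitrobenzoate F2, and methanolysis (K2CO3, MeOH, 0 °C) of F2 returns 12.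

Step 12. The facial course of the hydride addition next to the bulky α′‑silyl ether is argued by analogy and is not guaranteed. The fallback sets out from 16 and comes back at 17. If the reduction gives mainly the C1‑epimeric allylic alcohol F3 (hydroxyl cis to OTBS), that material is not discarded. It is inverted by Mitsunobu reaction (4‑nitrobenzoic acid, PPh3, DIAD, toluene, 0 °C → rt) to the C1 4‑nitrobenzoate F4, which has the required configuration. The activated 4‑nitrobenzoate is then cleaved selectively (K2CO3 0.2 equiv, MeOH, 0 °C) in the presence of the hindered angelate to give 17.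

Step 17. The α‑ketol is hindered and can epimerise or undergo ketol shift under warm basic acylation, and the angelate can drift to the tiglate. The fallback sets out from 19 and comes back at 22; it puts the ester on before the ketone exists, so the last step is a mild oxidation. First, 19 is esterified at the C1 hydroxyl (levulinic acid, N,N′‑diisopropylcarbodiimide, 4‑(dimethylamino)pyridine, CH2Cl2, rt) to the C1 levulinate F5. Bu4NF/AcOH in THF then removes the silyl group to give the C6 alcohol F6. The mixed anhydride 15 from the stock solution (Et3N, toluene, 70 °C) acylates this ordinary secondary alcohol to the angelate levulinate F7. Hydrazine acetate in pyridine/AcOH at 0 °C removes the levulinate to give the C1 alcohol F8. Finally, Dess–Martin periodinane with pyridine in CH2Cl2 oxidises F8 to 22.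

**Further compounds**
F1 | step 8 | (5S,6S)‑6‑[(tert‑butyldimethylsilyl)oxy]‑5‑[(3R)‑3‑hydroxyhexa‑1,5‑dien‑2‑yl]‑2‑methylcyclohex‑2‑en‑1‑one (C8 epimer of 12) | C=C([C@@H](CC=C)O)[C@@H]1CC=C(C)C(=O)[C@H]1O[Si](C)(C)C(C)(C)C
F2 | step 8 | (3S)‑2‑[(1S,2S)‑2‑[(tert‑butyldimethylsilyl)oxy]‑4‑methyl‑3‑oxocyclohex‑4‑en‑1‑yl]hexa‑1,5‑dien‑3‑yl 4‑nitrobenzoate | C=C([C@H](CC=C)OC(=O)c2ccc(cc2)[N+](=O)[O-])[C@@H]1CC=C(C)C(=O)[C@H]1O[Si](C)(C)C(C)(C)C
F3 | step 12 | (3S)‑2‑[(1S,2S,3R)‑2‑[(tert‑butyldimethylsilyl)oxy]‑3‑hydroxy‑4‑methylcyclohex‑4‑en‑1‑yl]‑6‑methylhepta‑1,5‑dien‑3‑yl (2Z)‑2‑methylbut‑2‑enoate (C1 epimer of 17) | C=C([C@H](CC=C(C)C)OC(=O)/C(C)=C\C)[C@@H]1CC=C(C)[C@@H](O)[C@H]1O[Si](C)(C)C(C)(C)C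
F4 | step 12 | (1S,5S,6S)‑6‑[(tert‑butyldimethylsilyl)oxy]‑2‑methyl‑5‑{(3S)‑6‑methyl‑3‑[(2Z)‑2‑methylbut‑2‑enoyloxy]hepta‑1,5‑dien‑2‑yl}cyclohex‑2‑en‑1‑yl 4‑nitrobenzoate | C=C([C@H](CC=C(C)C)OC(=O)/C(C)=C\C)[C@@H]1CC=C(C)[C@H](OC(=O)c2ccc(cc2)[N+](=O)[O-])[C@H]1O[Si](C)(C)C(C)(C)C
F5 | step 17 | 19 with its ring C1 hydroxyl esterified as the 4‑oxopentanoate (levulinate), all stereocentres as in 19 | C=C([C@H](C[C@H]1OC1(C)C)OC(=O)/C(C)=C\C)[C@@H]1C[C@@H]2O[C@]2(C)[C@H](OC(=O)CCC(C)=O)[C@H]1O[Si](C)(C)C(C)(C)C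
F6 | step 17 | F5 with the C6 silyl ether replaced by a free hydroxyl | C=C([C@H](C[C@H]1OC1(C)C)OC(=O)/C(C)=C\C)[C@@H]1C[C@@H]2O[C@]2(C)[C@H](OC(=O)CCC(C)=O)[C@H]1O
F7 | step 17 | F6 with the C6 hydroxyl esterified as the (2Z)‑2‑methylbut‑2‑enoate | C=C([C@H](C[C@H]1OC1(C)C)OC(=O)/C(C)=C\C)[C@@H]1C[C@@H]2O[C@]2(C)[C@H](OC(=O)CCC(C)=O)[C@H]1OC(=O)/C(C)=C\C
F8 | step 17 | C1 alcohol corresponding to 22 (C1 hydroxyl cis to the ring oxirane and side chain, both angelates in place) | C=C([C@H](C[C@H]1OC1(C)C)OC(=O)/C(C)=C\C)[C@@H]1C[C@@H]2O[C@]2(C)[C@H](O)[C@H]1OC(=O)/C(C)=C\C
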